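Ring C is disconnected at C3–C4 and at O1–C8a. The C4 carbonyl turns the ortho carbon C8a of ring A into an SNAr site once it carries fluorine, so a 2-fluorobenzoyl unit serves as a C4/C8a 1,3-dielectrophile and the enolate of a ring-B aryl methyl ketone as the matching C3/O1 dinucleophile. In one pot the two fully prenylated halves are joined: C-acylation of the lithium enolate by an acyl imidazolide, then closure of the diketonate oxygen onto C8a with loss of fluoride, which gives the complete flavone. Asymmetric copper hydride conjugate reduction then sets C2 as S, and acid removes the three MOM ethers.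

Key step: step 9

Remark: flavonoid numbering is used (O1, C2, C3, C4, C4a, C5–C8, C8a; ring B primed), the single stereocentre C2 of the target is S, and compounds 1 and 8 and the reagents named under "Reagents that add atoms" are taken as purchased.

Step 1
Reactants: 1 5-fluorobenzene-1,3-diol
Product: 2 1-fluoro-3,5-bis(methoxymethoxy)benzene
Conditions: MOMCl (2.6 equiv), i-Pr2NEt (3 equiv), CH2Cl2, 0 °C → rt
Reagents that add atoms: chloromethyl methyl ether, COCCl
Why: Williamson-type O-alkylation of both phenols should give the bis-MOM ether, a protecting group that tolerates the organometallic and basic steps ahead and is removed by acid at the end.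

Step 2
Reactants: 2 1-fluoro-3,5-bis(methoxymethoxy)benzene
Product: 3 1,3-dibromo-2-fluoro-4,6-bis(methoxymethoxy)benzene
Conditions: NBS (2.05 equiv), MeCN, 0 °C → rt, dark
Reagents that add atoms: N-bromosuccinimide, O=C1CCC(=O)N1Br
Why: Electrophilic aromatic bromination should occur twice at the carbons flanking fluorine, each para to one ether and ortho to the other, as 3,5-dialkoxytoluenes do, leaving the crowded carbon between the two ethers as C–H.

Step 3
Reactants: 3 1,3-dibromo-2-fluoro-4,6-bis(methoxymethoxy)benzene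
Product: 5 1-bromo-2-fluoro-4,6-bis(methoxymethoxy)-3-(3-methylbut-2-en-1-yl)benzene, via arylmagnesium chloride 4 (not isolated)
Conditions: i-PrMgCl·LiCl (1.05 equiv), THF, −20 °C; CuBr·SMe2 (10 mol %), prenyl bromide (1.3 equiv), −20 → 0 °C
Reagents that add atoms: 1-bromo-3-methylbut-2-ene, CC(C)=CCBr
Why: Bromine–magnesium exchange on the symmetric dibromide gives the same arylmagnesium from either bromine and should stop after one exchange because the product is electron-rich; the ortho-fluoro Grignard does not lose magnesium fluoride at this temperature, and copper-catalysed allylic substitution should take place at the primary carbon of prenyl bromide.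

Step 4
Reactants: 5 1-bromo-2-fluoro-4,6-bis(methoxymethoxy)-3-(3-methylbut-2-en-1-yl)benzene
Product: 7 2-fluoro-4,6-bis(methoxymethoxy)-3-(3-methylbut-2-en-1-yl)benzoic acid, via aryllithium 6 (not isolated)
Conditions: n-BuLi (1.1 equiv), THF, −78 °C, 10 min; CO2 (gas), −78 °C → rt; 1 M HCl, 0 °C, to pH 3
Reagents that add atoms: carbon dioxide, O=C=O
Why: Bromine–lithium exchange followed by carboxylation should give the acid, since at −78 °C the ortho-fluoroaryllithium is trapped by CO2 before it can eliminate LiF.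

Step 5
Reactants: 8 1-(3,4-dihydroxyphenyl)ethan-1-one
Product: 9 1-[3-hydroxy-4-(2-methylbut-3-yn-2-yloxy)phenyl]ethan-1-one
Conditions: 3-chloro-3-methylbut-1-yne (1.2 equiv), DBU (1.3 equiv), CuCl2·2H2O (1 mol %), MeCN, 0 °C
Reagents that add atoms: 3-chloro-3-methylbut-1-yne, CC(C)(Cl)C#C
Why: Copper-catalysed propargylic etherification should alkylate only the 4-OH, because one equivalent of base ionises the phenol para to the acetyl group, which is by far the more acidic.

Step 6
Reactants: 9 1-[3-hydroxy-4-(2-methylbut-3-yn-2-yloxy)phenyl]ethan-1-one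
Product: 10 1-[3-(2-methylbut-3-en-2-yloxy)-4-(2-methylbut-3-yn-2-yloxy)phenyl]ethan-1-one
Conditions: tert-butyl 2-methylbut-3-en-2-yl carbonate (1.5 equiv), Pd(PPh3)4 (3 mol %), THF, 4 Å sieves, 0 °C
Reagents that add atoms: tert-butyl 2-methylbut-3-en-2-yl carbonate, CC(C)(C)OC(=O)OC(C)(C)C=C
Why: Tsuji–Trost O-allylation, in which the phenoxide attacks the dimethylallyl palladium complex at its substituted terminus under kinetic control at low temperature, should give the 1,1-dimethylallyl ether.

Step 7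
Reactants: 10 1-[3-(2-methylbut-3-en-2-yloxy)-4-(2-methylbut-3-yn-2-yloxy)phenyl]ethan-1-one
Product: 12 1-[8-hydroxy-2,2-dimethyl-7-(3-methylbut-2-en-1-yl)-2H-chromen-6-yl]ethan-1-one, via mono-rearranged phenol 11 (not isolated)
Conditions: PhNEt2, 160 °C, sealed tube, argon
Reagents that add atoms: none
Why: Two aromatic Claisen rearrangements should run in one heating: the allyl ether shifts to its only free ortho carbon and delivers a normal prenyl group, while the propargyl ether shifts to its only free ortho carbon and closes the 2,2-dimethylchromene by 1,5-hydrogen shift and oxa-6π electrocyclisation.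

Step 8
Reactants: 12 1-[8-hydroxy-2,2-dimethyl-7-(3-methylbut-2-en-1-yl)-2H-chromen-6-yl]ethan-1-one
Product: 13 1-[8-(methoxymethoxy)-2,2-dimethyl-7-(3-methylbut-2-en-1-yl)-2H-chromen-6-yl]ethan-1-one
Conditions: MOMCl (1.5 equiv), i-Pr2NEt (2 equiv), CH2Cl2, 0 → 40 °C
Reagents that add atoms: chloromethyl methyl ether, COCCl
Why: Williamson-type O-alkylation masks the remaining phenol so that only the methyl ketone is deprotonated in the next step.

Step 9
Reactants: 7 2-fluoro-4,6-bis(methoxymethoxy)-3-(3-methylbut-2-en-1-yl)benzoic acid, 13 1-[8-(methoxymethoxy)-2,2-dimethyl-7-(3-methylbut-2-en-1-yl)-2H-chromen-6-yl]ethan-1-one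
Product: 17 5,7-bis(methoxymethoxy)-2-[8-(methoxymethoxy)-2,2-dimethyl-7-(3-methylbut-2-en-1-yl)-2H-chromen-6-yl]-8-(3-methylbut-2-en-1-yl)-4H-chromen-4-one, via acyl imidazolide 14 (not isolated), via lithium enolate 15 (not isolated), via lithium diketonate 16 (not isolated)
Conditions: 7, CDI (1.1 equiv), THF, rt, 1 h; added to 13 and LiN(SiMe3)2 (3.3 equiv), THF, −78 → 0 °C; then DMF, 80 °C; AcOH quench
Reagents that add atoms: none
Why: The lithium enolate 15 attacks the acyl imidazolide 14 at carbon in a Claisen-type condensation, which forms the C3–C4 bond and, after loss of imidazolide and deprotonation, leaves the lithium β-diketonate 16. On heating, the diketonate oxygen on the ring-B side (the future O1) adds to C8a of ring A, which is ortho to the C4 carbonyl and carries fluorine, and the Meisenheimer adduct expels fluoride (addition–elimination SNAr), forming the O1–C8a bond and the pyranone ring C. The closest known reaction type is the flavone and chromone synthesis from ortho-halobenzoyl electrophiles and ketone enolates, the oxygen counterpart of the cycloaracylation used for quinolones. Ring C closes by a 6-exo-trig addition of the enolate oxygen to the arene carbon, made irreversible by rearomatisation with loss of fluoride. No stereocentre is formed, since C2 becomes sp2 and is set in step 10. The step needs C- over O-acylation, which the lithium counter-ion in THF, the imidazolide donor and the excess base that holds the product as diketonate should secure, and it needs substitution at the right carbon, which is secured because fluorine sits only at C8a while C5 and C7 carry alkoxy groups that are poor leaving groups.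

Step 10
Reactants: 17 5,7-bis(methoxymethoxy)-2-[8-(methoxymethoxy)-2,2-dimethyl-7-(3-methylbut-2-en-1-yl)-2H-chromen-6-yl]-8-(3-methylbut-2-en-1-yl)-4H-chromen-4-one
Product: 19 (2S)-5,7-bis(methoxymethoxy)-2-[8-(methoxymethoxy)-2,2-dimethyl-7-(3-methylbut-2-en-1-yl)-2H-chromen-6-yl]-8-(3-methylbut-2-en-1-yl)-2,3-dihydro-4H-chromen-4-one, via silyl enol ether 18 (not isolated)
Conditions: Cu(OAc)2·H2O (5 mol %), (S)-DTBM-SEGPHOS (5.5 mol %), (EtO)2MeSiH (3 equiv), toluene, 0 °C → rt; then 0.5 M HCl–THF, 0 °C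
Reagents that add atoms: none
Why: Asymmetric copper hydride conjugate reduction should deliver hydride to C2 of the enone only, with the face chosen by the chiral bisphosphine (the ligand antipode is taken if a first small-scale run shows the opposite sense), and trapping of the enolate as silyl enol ether 18 guards against 1,2-reduction and against β-elimination of the aryloxide before mild acid releases the ketone.

Step 11
Reactants: 19 (2S)-5,7-bis(methoxymethoxy)-2-[8-(methoxymethoxy)-2,2-dimethyl-7-(3-methylbut-2-en-1-yl)-2H-chromen-6-yl]-8-(3-methylbut-2-en-1-yl)-2,3-dihydro-4H-chromen-4-one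
Product: 20 (2S)-5,7-dihydroxy-2-[8-hydroxy-2,2-dimethyl-7-(3-methylbut-2-en-1-yl)-2H-chromen-6-yl]-8-(3-methylbut-2-en-1-yl)-2,3-dihydro-4H-chromen-4-one
Conditions: 3 M aqueous HCl–MeOH (1:6), 45 °C
Reagents that add atoms: none
Why: Acid-catalysed acetal cleavage (transacetalisation to methanol) should free the three phenols, and C2 should keep its configuration because ring opening of a flavanone by retro-oxa-Michael reaction needs base.

Compound list
1 | 5-fluorobenzene-1,3-diol | Oc1cc(O)cc(F)c1 | starting material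
2 | 1-fluoro-3,5-bis(methoxymethoxy)benzene | COCOc1cc(F)cc(OCOC)c1 | intermediate
3 | 1,3-dibromo-2-fluoro-4,6-bis(methoxymethoxy)benzene | COCOc1cc(OCOC)c(Br)c(F)c1Br | intermediate
4 | [3-bromo-2-fluoro-4,6-bis(methoxymethoxy)phenyl]magnesium chloride | COCOc1cc(OCOC)c(Br)c(F)c1[Mg]Cl | intermediate (not isolated)
5 | 1-bromo-2-fluoro-4,6-bis(methoxymethoxy)-3-(3-methylbut-2-en-1-yl)benzene | COCOc1cc(OCOC)c(CC=C(C)C)c(F)c1Br | intermediate
6 | [2-fluoro-4,6-bis(methoxymethoxy)-3-(3-methylbut-2-en-1-yl)phenyl]lithium | [Li]c1c(F)c(CC=C(C)C)c(OCOC)cc1OCOC | intermediate (not isolated)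
7 | 2-fluoro-4,6-bis(methoxymethoxy)-3-(3-methylbut-2-en-1-yl)benzoic acid | COCOc1cc(OCOC)c(CC=C(C)C)c(F)c1C(=O)O | intermediate
8 | 1-(3,4-dihydroxyphenyl)ethan-1-one | CC(=O)c1ccc(O)c(O)c1 | starting material
9 | 1-[3-hydroxy-4-(2-methylbut-3-yn-2-yloxy)phenyl]ethan-1-one | CC(=O)c1ccc(OC(C)(C)C#C)c(O)c1 | intermediate
10 | 1-[3-(2-methylbut-3-en-2-yloxy)-4-(2-methylbut-3-yn-2-yloxy)phenyl]ethan-1-one | CC(=O)c1ccc(OC(C)(C)C#C)c(OC(C)(C)C=C)c1 | intermediate
11 | 1-[3-hydroxy-2-(3-methylbut-2-en-1-yl)-4-(2-methylbut-3-yn-2-yloxy)phenyl]ethan-1-one | CC(=O)c1ccc(OC(C)(C)C#C)c(O)c1CC=C(C)C | intermediate (not isolated)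
12 | 1-[8-hydroxy-2,2-dimethyl-7-(3-methylbut-2-en-1-yl)-2H-chromen-6-yl]ethan-1-one | CC(=O)c1cc2C=CC(C)(C)Oc2c(O)c1CC=C(C)C | intermediate
13 | 1-[8-(methoxymethoxy)-2,2-dimethyl-7-(3-methylbut-2-en-1-yl)-2H-chromen-6-yl]ethan-1-one | CC(=O)c1cc2C=CC(C)(C)Oc2c(OCOC)c1CC=C(C)C | intermediate
14 | [2-fluoro-4,6-bis(methoxymethoxy)-3-(3-methylbut-2-en-1-yl)phenyl](1H-imidazol-1-yl)methanone | COCOc1cc(OCOC)c(CC=C(C)C)c(F)c1C(=O)n1ccnc1 | intermediate (not isolated)
15 | lithium enolate of 13 | [Li]OC(=C)c1cc2C=CC(C)(C)Oc2c(OCOC)c1CC=C(C)C | intermediate (not isolated)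
16 | lithium enolate of 1-[2-fluoro-4,6-bis(methoxymethoxy)-3-(3-methylbut-2-en-1-yl)phenyl]-3-[8-(methoxymethoxy)-2,2-dimethyl-7-(3-methylbut-2-en-1-yl)-2H-chromen-6-yl]propane-1,3-dione | COCOc1cc(OCOC)c(CC=C(C)C)c(F)c1C(=O)C=C(O[Li])c1cc2C=CC(C)(C)Oc2c(OCOC)c1CC=C(C)C | intermediate (not isolated)
17 | 5,7-bis(methoxymethoxy)-2-[8-(methoxymethoxy)-2,2-dimethyl-7-(3-methylbut-2-en-1-yl)-2H-chromen-6-yl]-8-(3-methylbut-2-en-1-yl)-4H-chromen-4-one | COCOc1cc(OCOC)c2c(c1CC=C(C)C)oc(cc2=O)-c1cc2C=CC(C)(C)Oc2c(OCOC)c1CC=C(C)C | intermediate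
18 | (2S)-4-{[diethoxy(methyl)silyl]oxy}-5,7-bis(methoxymethoxy)-2-[8-(methoxymethoxy)-2,2-dimethyl-7-(3-methylbut-2-en-1-yl)-2H-chromen-6-yl]-8-(3-methylbut-2-en-1-yl)-2H-chromene | CC(C)=CCc1c([C@@H]2C=C(O[Si](C)(OCC)OCC)c3c(OCOC)cc(OCOC)c(CC=C(C)C)c3O2)cc2c(c1OCOC)OC(C)(C)C=C2 | intermediate (not isolated)
19 | (2S)-5,7-bis(methoxymethoxy)-2-[8-(methoxymethoxy)-2,2-dimethyl-7-(3-methylbut-2-en-1-yl)-2H-chromen-6-yl]-8-(3-methylbut-2-en-1-yl)-2,3-dihydro-4H-chromen-4-one | CC(C)=CCc1c([C@@H]2CC(=O)c3c(OCOC)cc(OCOC)c(CC=C(C)C)c3O2)cc2c(c1OCOC)OC(C)(C)C=C2 | intermediate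
20 | (2S)-5,7-dihydroxy-2-[8-hydroxy-2,2-dimethyl-7-(3-methylbut-2-en-1-yl)-2H-chromen-6-yl]-8-(3-methylbut-2-en-1-yl)-2,3-dihydro-4H-chromen-4-one | CC(C)=CCc1c([C@@H]2CC(=O)c3c(O)cc(O)c(CC=C(C)C)c3O2)cc2c(c1O)OC(C)(C)C=C2 | target

Total step count: 11. Longest linear sequence: 7 steps (steps 1–4 or steps 5–8, then steps 9–11).

Steps most likely to fail

Step 10. Facial discrimination in hydride delivery may be poor because the 2-aryl group is twisted by its ortho prenyl group, and 1,2-reduction or hydrocupration of the chromene double bond may compete. The fallback sets out from 17. Non-selective conjugate reduction with Cu(OAc)2·H2O, 1,2-bis(diphenylphosphino)benzene, (EtO)2MeSiH and t-BuOH in toluene should give the racemic flavanone F1. Asymmetric transfer hydrogenation under kinetic resolution with [Cp*RhCl((R,R)-TsDPEN)] and HCO2H–Et3N at rt is then expected, from the usual sense of this catalyst with aryl ketones, to reduce the 2R enantiomer to the cis-(2R,4R)-flavan-4-ol F2. The unreduced 2S ketone is separated by chromatography, and the route is rejoined at 19.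

Step 9. O-acylation or double acylation of the enolate may compete, and ring closure may be slow at a fluorinated carbon flanked by two ortho substituents on an electron-rich ring, with decay of the lithium-chelated diketonate on long heating. The fallback sets out from 13 and 7.
- Ketone 13 is converted with LDA and ClP(O)(OEt)2 into the enol phosphate F3, and a further 2.2 equiv of LDA (−78 °C → rt) eliminates it to the terminal alkyne F4.
- n-BuLi gives the lithium acetylide F5, which is acylated by imidazolide 14 (made from 7 and CDI as before) to the ynone F6.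
- (E)-Benzaldoxime and K2CO3 in DMF at 60–80 °C act as a hydroxide surrogate: oxa-Michael addition gives the O-vinyl oxime F7, base-induced loss of benzonitrile gives the potassium diketonate F8, and this more nucleophilic enolate closes by SNAr.

The route is rejoined at 17.

Step 7. Thermal loss of the tertiary allyl group as isoprene, and heat-induced cyclisation of the new ortho-prenyl phenol onto its own side chain, may compete with the two sigmatropic shifts. The fallback sets out from 9 and replaces the allyl Claisen rearrangement by directed ortho-metalation.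
- Heating 9 alone (PhNEt2, 160 °C) gives the chromene phenol F9.
- Ethylene glycol and PPTS in benzene with water removal give the dioxolane phenol F10, and MOMCl with i-Pr2NEt gives the MOM ether F11.
- s-BuLi–TMEDA in THF at −78 °C should lithiate C7, the only carbon between the MOM ether and the dioxolane, to give the aryllithium F12.
- CuBr·SMe2 and prenyl bromide give the prenylated dioxolane F13, and PPTS in acetone–water removes the ketal.

The route is rejoined at 13.

Further compounds
F1 | step 10 | racemic 5,7-bis(methoxymethoxy)-2-[8-(methoxymethoxy)-2,2-dimethyl-7-(3-methylbut-2-en-1-yl)-2H-chromen-6-yl]-8-(3-methylbut-2-en-1-yl)-2,3-dihydro-4H-chromen-4-one | CC(C)=CCc1c(C2CC(=O)c3c(OCOC)cc(OCOC)c(CC=C(C)C)c3O2)cc2c(c1OCOC)OC(C)(C)C=C2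
F2 | step 10 | (2R,4R)-5,7-bis(methoxymethoxy)-2-[8-(methoxymethoxy)-2,2-dimethyl-7-(3-methylbut-2-en-1-yl)-2H-chromen-6-yl]-8-(3-methylbut-2-en-1-yl)-3,4-dihydro-2H-chromen-4-ol | CC(C)=CCc1c([C@H]2C[C@@H](O)c3c(OCOC)cc(OCOC)c(CC=C(C)C)c3O2)cc2c(c1OCOC)OC(C)(C)C=C2
F3 | step 9 | diethyl 1-[8-(methoxymethoxy)-2,2-dimethyl-7-(3-methylbut-2-en-1-yl)-2H-chromen-6-yl]ethenyl phosphate | C=C(OP(=O)(OCC)OCC)c1cc2C=CC(C)(C)Oc2c(OCOC)c1CC=C(C)C
F4 | step 9 | 6-ethynyl-8-(methoxymethoxy)-2,2-dimethyl-7-(3-methylbut-2-en-1-yl)-2H-chromene | C#Cc1cc2C=CC(C)(C)Oc2c(OCOC)c1CC=C(C)C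
F5 | step 9 | lithium acetylide of F4 | [Li]C#Cc1cc2C=CC(C)(C)Oc2c(OCOC)c1CC=C(C)C
F6 | step 9 | 1-[2-fluoro-4,6-bis(methoxymethoxy)-3-(3-methylbut-2-en-1-yl)phenyl]-3-[8-(methoxymethoxy)-2,2-dimethyl-7-(3-methylbut-2-en-1-yl)-2H-chromen-6-yl]prop-2-yn-1-one | COCOc1cc(OCOC)c(CC=C(C)C)c(F)c1C(=O)C#Cc1cc2C=CC(C)(C)Oc2c(OCOC)c1CC=C(C)C
F7 | step 9 | O-vinyl oxime adduct of F6 with benzaldoxime | COCOc1cc(OCOC)c(CC=C(C)C)c(F)c1C(=O)C=C(ON=Cc1ccccc1)c1cc2C=CC(C)(C)Oc2c(OCOC)c1CC=C(C)C
F8 | step 9 | potassium enolate of the 1,3-diketone (potassium counterpart of 16) | COCOc1cc(OCOC)c(CC=C(C)C)c(F)c1C(=O)C=C(O[K])c1cc2C=CC(C)(C)Oc2c(OCOC)c1CC=C(C)C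
F9 | step 7 | 1-(8-hydroxy-2,2-dimethyl-2H-chromen-6-yl)ethan-1-one | CC(=O)c1cc(O)c2OC(C)(C)C=Cc2c1
F10 | step 7 | 2,2-dimethyl-6-(2-methyl-1,3-dioxolan-2-yl)-2H-chromen-8-ol | CC1(OCCO1)c1cc(O)c2OC(C)(C)C=Cc2c1
F11 | step 7 | 8-(methoxymethoxy)-2,2-dimethyl-6-(2-methyl-1,3-dioxolan-2-yl)-2H-chromene | CC1(OCCO1)c1cc(OCOC)c2OC(C)(C)C=Cc2c1
F12 | step 7 | 7-lithio derivative of F11 | CC1(OCCO1)c1cc2C=CC(C)(C)Oc2c(OCOC)c1[Li]
F13 | step 7 | 8-(methoxymethoxy)-2,2-dimethyl-6-(2-methyl-1,3-dioxolan-2-yl)-7-(3-methylbut-2-en-1-yl)-2H-chromene | CC1(OCCO1)c1cc2C=CC(C)(C)Oc2c(OCOC)c1CC=C(C)C
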